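**Plan**
- Retrosynthesis: the nine O-benzyl groups are removed first; then ring C of the upper, 3-deoxy flavan unit is cut at C2–C3 and at C4–C4a. This leaves an O-aryl oxocarbenium ion (upper ring A, O1, C2 and its catechol ring) and a protected 8-vinylcatechin (upper C3, C4 and the whole lower unit).
- Enabling feature: upper C3 is a bare CH2, and upper C4 is a benzylic carbon on C8 of catechin ring A, which carries oxygen at both ortho positions (O1, O7) and the para position (O5). An 8-vinyl group is therefore a very nucleophilic styrene and the C4 cation it leaves is strongly stabilised. Upper ring A is a phloroglucinol that is alkylated ortho to O1.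
- Forward: (+)-catechin → tetra-O-benzyl → 8-bromo → penta-O-benzyl → 8-vinyl (fragment 1). 3,4-Bis(benzyloxy)benzaldehyde → dimethyl acetal → aryl methyl mixed acetal with 3,5-bis(benzyloxy)phenol (fragment 2). An oxa-Povarov [4+2] joins the fragments and closes upper ring C; hydrogenolysis finishes.
- Stereochemistry: lower C2 (R) and C3 (S) are bought with (+)-catechin. Upper C2 (S) is set by the chiral counter-anion of a Brønsted acid in the oxa-Povarov step. Upper C4 (S) is relayed from C2 in the same event (2,4-cis).

Key step: step 7

Assumption: the sense of induction of a given antipode of the chiral acid cannot be fixed on paper; both antipodes are accessible and the one that favours the (2S,4S) diastereomer is to be used.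

**Step 1**
Reactants: 1 (+)-catechin
Product: 2 (2R,3S)-5,7,3',4'-tetra-O-benzylcatechin
Conditions: BnBr (4.4 equiv), K2CO3, DMF, 0 °C to rt
Reagents that add atoms: benzyl bromide, BrCc1ccccc1
Why: Williamson etherification of the four phenols, which are far more acidic than the secondary 3-OH, so carbonate should leave the 3-OH free and the C2/C3 configuration untouched.

**Step 2**
Reactants: 2 (2R,3S)-5,7,3',4'-tetra-O-benzylcatechin
Product: 3 (2R,3S)-8-bromo-5,7,3',4'-tetra-O-benzylcatechin
Conditions: NBS (1.0 equiv), CH2Cl2, −78 °C to rt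
Reagents that add atoms: N-bromosuccinimide, O=C1CCC(=O)N1Br
Why: Electrophilic aromatic bromination of the phloroglucinol-type ring A, for which C8 (flanked by O1 and O7) is the preferred site in benzylated catechins; one equivalent at low temperature should avoid 6,8-dibromination.

**Step 3**
Reactants: 3 (2R,3S)-8-bromo-5,7,3',4'-tetra-O-benzylcatechin
Product: 4 (2R,3S)-8-bromo-3,5,7,3',4'-penta-O-benzylcatechin
Conditions: NaH, BnBr, DMF, 0 °C to rt
Reagents that add atoms: benzyl bromide, BrCc1ccccc1
Why: Williamson etherification of the remaining secondary alcohol through its sodium alkoxide; no stereocentre is touched and the aryl bromide is inert.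

**Step 4**
Reactants: 4 (2R,3S)-8-bromo-3,5,7,3',4'-penta-O-benzylcatechin
Product: 5 (2R,3S)-8-vinyl-3,5,7,3',4'-penta-O-benzylcatechin
Conditions: vinylboronic acid pinacol ester, Pd(OAc)2 (5 mol %), SPhos (10 mol %), K3PO4, toluene/H2O, 90 °C
Reagents that add atoms: vinylboronic acid pinacol ester, C=CB1OC(C)(C)C(C)(C)O1
Why: Suzuki–Miyaura coupling; the biaryl phosphine SPhos is suited to oxidative addition and transmetalation at the di-ortho-substituted, electron-rich C8–Br bond.

**Step 5**
Reactants: 6 3,4-bis(benzyloxy)benzaldehyde
Product: 7 3,4-bis(benzyloxy)benzaldehyde dimethyl acetal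
Conditions: HC(OMe)3, p-TsOH·H2O (cat.), MeOH, rt; Et3N quench
Reagents that add atoms: trimethyl orthoformate, COC(OC)OC; methanol, CO
Why: Acid-catalysed acetalisation, driven to completion by the orthoformate as water scavenger.

**Step 6**
Reactants: 7 3,4-bis(benzyloxy)benzaldehyde dimethyl acetal; 8 3,5-bis(benzyloxy)phenol
Product: 10 racemic 3,5-bis(benzyloxy)phenyl methyl acetal of 3,4-bis(benzyloxy)benzaldehyde, via chloro ether 9 (not isolated)
Conditions: AcCl (1.05 equiv), SOCl2 (2 mol %), CH2Cl2, 0 °C to rt; then 8, iPr2NEt, CH2Cl2, 0 °C to rt; basic alumina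
Reagents that add atoms: none
Why: Acetal–acyl chloride exchange gives the alpha-chloro ether (as in the preparation of chloromethyl methyl ether from dimethoxymethane), which O-alkylates the phenol by an SN1-type substitution as in MOM-ether formation; the acetal carbon is racemic, which does not matter because it becomes planar in step 7.

**Step 7**
Reactants: 10 racemic 3,5-bis(benzyloxy)phenyl methyl acetal of 3,4-bis(benzyloxy)benzaldehyde; 5 (2R,3S)-8-vinyl-3,5,7,3',4'-penta-O-benzylcatechin
Product: 13 nona-O-benzyl ether of the target, via aryl oxocarbenium ion 11 (not isolated), via benzylic cation 12 (not isolated)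
Conditions: chiral BINOL-derived N-triflyl phosphoramide with 3,3'-bis(2,4,6-triisopropylphenyl) groups (10 mol %), 5 Å molecular sieves, CH2Cl2, −60 °C, slow addition of 5 to 10 (1.5 equiv)
Reagents that add atoms: none
Why: Proposed new method: the chiral acid protonates the more basic methoxy oxygen of 10 and expels methanol (taken up by the sieves) to give the aryl oxocarbenium ion 11 as a contact ion pair with the chiral phosphoramide anion, the terminal CH2 of the vinyl group of 5 adds to its carbenium carbon (new C2–C3 bond) to give the benzylic cation 12, and 12 alkylates the phenoxy ring ortho to the ether oxygen (new C4–C4a bond) before a proton returns to the anion, so the acid turns over. The closest known reaction type is the SnCl4-promoted oxa-Povarov reaction of aryl methyl mixed acetals with styrenes, which gives racemic 2,4-cis-2,4-diarylchromans, taken together with chiral-Brønsted-acid-catalysed aza-Povarov reactions and counter-anion-directed additions to oxocarbenium ions; what is new is the catalytic, anion-controlled version on the oxygen 2-oxadiene cation. Ring C of the upper unit closes in the second bond-forming event by a 6-endo-trig cation–arene (Friedel–Crafts) closure, the overall change being a stepwise formal [4+2] cycloaddition. C2 is set by the chiral anion, which covers one face of the planar oxocarbenium ion in the first C–C bond formation, and C4 is relayed from C2 in the chair-like closure that places the C2 catechol ring and the C4 catechin unit both pseudo-equatorial (2,4-cis, hence 4S from 2S). The step needs Markovnikov addition, secured by O1, O5 and O7 ortho, para and ortho to C8 of catechin ring A, which stabilise the C4 cation, and a single site of ring closure, secured by the symmetry of the 3,5-bis(benzyloxy)phenoxy ring, whose two ortho positions are equivalent and whose para position cannot reach. Because 5 is enantiopure, attack on the wrong face of 11 would give a diastereomer of 13 and not its enantiomer, so incomplete catalyst control should cost material but not optical purity once that diastereomer is removed by chromatography.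

**Step 8**
Reactants: 13 nona-O-benzyl ether of the target
Product: 14 the target (2,4-cis)
Conditions: H2 (1 atm), Pd(OH)2/C, THF/MeOH 1:1, rt
Reagents that add atoms: none
Why: Hydrogenolysis of the nine benzyl ethers over Pd(OH)2/C is the standard finish of benzyl-protected proanthocyanidin syntheses; low pressure and a neutral medium should keep the cyclic benzylic C2–O1 bonds and the C4–C8 bond intact.

**Compound list**
1 | (+)-catechin, (2R,3S) | Oc1cc(O)c2c(c1)O[C@H](c1ccc(O)c(O)c1)[C@@H](O)C2 | starting material
2 | (2R,3S)-5,7,3',4'-tetra-O-benzylcatechin | c3ccccc3COc1cc(OCc3ccccc3)c2c(c1)O[C@H](c1ccc(OCc3ccccc3)c(OCc3ccccc3)c1)[C@@H](O)C2 | intermediate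
3 | (2R,3S)-8-bromo-5,7,3',4'-tetra-O-benzylcatechin | Brc1c(OCc3ccccc3)cc(OCc3ccccc3)c2c1O[C@H](c1ccc(OCc3ccccc3)c(OCc3ccccc3)c1)[C@@H](O)C2 | intermediate
4 | (2R,3S)-8-bromo-3,5,7,3',4'-penta-O-benzylcatechin | Brc1c(OCc3ccccc3)cc(OCc3ccccc3)c2c1O[C@H](c1ccc(OCc3ccccc3)c(OCc3ccccc3)c1)[C@@H](OCc3ccccc3)C2 | intermediate
5 | (2R,3S)-8-vinyl-3,5,7,3',4'-penta-O-benzylcatechin | C=Cc1c(OCc3ccccc3)cc(OCc3ccccc3)c2c1O[C@H](c1ccc(OCc3ccccc3)c(OCc3ccccc3)c1)[C@@H](OCc3ccccc3)C2 | intermediate
6 | 3,4-bis(benzyloxy)benzaldehyde | O=Cc1ccc(OCc3ccccc3)c(OCc3ccccc3)c1 | starting material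
7 | 3,4-bis(benzyloxy)benzaldehyde dimethyl acetal | COC(OC)c1ccc(OCc3ccccc3)c(OCc3ccccc3)c1 | intermediate
8 | 3,5-bis(benzyloxy)phenol | Oc1cc(OCc3ccccc3)cc(OCc3ccccc3)c1 | starting material
9 | 1,2-bis(benzyloxy)-4-[chloro(methoxy)methyl]benzene, racemic (not isolated) | COC(Cl)c1ccc(OCc3ccccc3)c(OCc3ccccc3)c1 | intermediate
10 | 3,5-bis(benzyloxy)phenyl methyl acetal of 3,4-bis(benzyloxy)benzaldehyde, racemic | COC(Oc1cc(OCc3ccccc3)cc(OCc3ccccc3)c1)c1ccc(OCc3ccccc3)c(OCc3ccccc3)c1 | intermediate
11 | O-[3,5-bis(benzyloxy)phenyl] oxocarbenium ion of 3,4-bis(benzyloxy)benzaldehyde (not isolated) | c3ccccc3COc1cc(OCc3ccccc3)cc(c1)[O+]=Cc1ccc(OCc3ccccc3)c(OCc3ccccc3)c1 | intermediate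
12 | benzylic cation: (3S)-3-[3,5-bis(benzyloxy)phenoxy]-3-[3,4-bis(benzyloxy)phenyl]-1-(penta-O-benzylcatechin-8-yl)propan-1-ylium (not isolated) | c3ccccc3COc1cc(OCc3ccccc3)cc(c1)O[C@H](c1ccc(OCc3ccccc3)c(OCc3ccccc3)c1)C[CH+]c1c(OCc3ccccc3)cc(OCc3ccccc3)c2c1O[C@H](c1ccc(OCc3ccccc3)c(OCc3ccccc3)c1)[C@@H](OCc3ccccc3)C2 | intermediate
13 | nona-O-benzyl ether of the target: 5,7,3',4'-tetra-O-benzyl-2,4-cis-flavan linked C4→C8 to 3,5,7,3',4'-penta-O-benzylcatechin | c3ccccc3COc1cc(OCc3ccccc3)c2c(c1)O[C@H](c1ccc(OCc3ccccc3)c(OCc3ccccc3)c1)C[C@@H]2c1c(OCc3ccccc3)cc(OCc3ccccc3)c2c1O[C@H](c1ccc(OCc3ccccc3)c(OCc3ccccc3)c1)[C@@H](OCc3ccccc3)C2 | intermediate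
14 | target | Oc1cc(O)c2c(c1)O[C@H](c1ccc(O)c(O)c1)C[C@@H]2c1c(O)cc(O)c2c1O[C@H](c1ccc(O)c(O)c1)[C@@H](O)C2 | target

**Totals**
Total step count: 8. Longest linear sequence: 6 (steps 1, 2, 3, 4, 7, 8).

**Steps most likely to fail**

1. Step 7 (proposed new method). Three things may go wrong:
   - The chiral anion may discriminate poorly between the faces of an oxocarbenium ion that offers it no hydrogen-bonding handle.
   - The acid may protonate the very electron-rich styrene and start cationic oligomerisation.
   - The acetal may ionise at the aryloxy instead of the methoxy oxygen.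

2. Step 6. The electron-rich alpha-chloro ether may decompose before it is trapped, the phenol may be alkylated on carbon instead of oxygen, and the mixed acetal may hydrolyse during purification. Fallback (oxidative route to the same acetal, no chloro ether): phenol 8 would be alkylated with commercial 3,4-bis(benzyloxy)benzyl chloride (ClCc1ccc(OCc2ccccc2)c(OCc2ccccc2)c1; K2CO3, DMF, rt) to give 3,5-bis(benzyloxy)phenyl 3,4-bis(benzyloxy)benzyl ether F1. DDQ with MeOH and 4 Å molecular sieves in CH2Cl2 at 0 °C should then abstract hydride from the 3,4-dialkoxybenzylic CH2, as in the oxidative cleavage of dimethoxybenzyl ethers, and the oxocarbenium ion so formed would be trapped by methanol. This fallback sets out from 8 and comes back to the route at 10.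

3. Step 4. Oxidative addition into the hindered, electron-rich C8–Br bond may be slow, and protodebromination may compete. Fallback (carbonyl olefination instead of cross-coupling): bromide 4 would undergo bromine–lithium exchange (n-BuLi, THF, −78 °C) and formylation with DMF to give (2R,3S)-8-formyl-3,5,7,3',4'-penta-O-benzylcatechin F2. Wittig methylenation (Ph3PCH3Br, KOtBu, THF, 0 °C) should then give the styrene. This fallback sets out from 4 and comes back to the route at 5.

**Further compounds**
F1 | step 6 | 3,5-bis(benzyloxy)phenyl 3,4-bis(benzyloxy)benzyl ether | c3ccccc3COc1cc(OCc3ccccc3)cc(c1)OCc1ccc(OCc3ccccc3)c(OCc3ccccc3)c1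
F2 | step 4 | (2R,3S)-8-formyl-3,5,7,3',4'-penta-O-benzylcatechin | O=Cc1c(OCc3ccccc3)cc(OCc3ccccc3)c2c1O[C@H](c1ccc(OCc3ccccc3)c(OCc3ccccc3)c1)[C@@H](OCc3ccccc3)C2
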